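**Plan**

- The target is hexacosyl 3-(4-hydroxyphenyl)propanoate. The retrosynthesis cuts, in order: the phenolic O–acetyl bond (a protecting group), the C2–C3 bond of the hexacosyl chain, and the ester C(=O)–O bond to a 3-hydroxypropanoate unit.
- Forward: phloretic acid is O-acetylated, esterified with tert-butyl 3-hydroxypropanoate, and the tert-butyl ester is removed to give a β-acyloxy acid.
- This acid and pentacosanoic acid are joined by anodic decarboxylative radical cross-coupling (mixed Kolbe electrolysis), which builds the C26 chain from a C24 and a C2 piece; the acetate is then removed.
- Enabling feature: C2 and C3 of the O-alkyl chain are both unbranched sp3 CH2 carbons with no α-heteroatom (the ester oxygen sits on C1, β to C2), so each is accessible as a primary radical from a carboxylic acid. The only ring, the para-disubstituted benzene, is remote, and its phenolic oxygen is masked as the acetate to resist the anode.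
- Stereochemistry: the target has no stereocentre and no double-bond geometry, so nothing has to be set.

Key step: step 4

Remark: the target is achiral, so the requirement of a single enantiomer is met without any stereocontrol.

**Step 1**
Reactants: 1 3-(4-hydroxyphenyl)propanoic acid (phloretic acid)
Product: 2 3-(4-acetoxyphenyl)propanoic acid
Conditions: Ac2O (1.3 equiv), aq. NaOH (2.2 equiv), 0 °C; then aq. HCl to pH 2
Reagents that add atoms: acetic anhydride, CC(=O)OC(C)=O
Why: Schotten–Baumann-type O-acetylation in cold aqueous alkali should acylate the phenoxide of the dianion, while the carboxyl group is recovered free on acidification because any mixed anhydride is hydrolysed in water.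

**Step 2**
Reactants: 2 3-(4-acetoxyphenyl)propanoic acid; 3 tert-butyl 3-hydroxypropanoate
Product: 4 tert-butyl 3-{[3-(4-acetoxyphenyl)propanoyl]oxy}propanoate
Conditions: DCC (1.1 equiv), DMAP (5 mol%), CH2Cl2, 0 °C to rt
Reagents that add atoms: none
Why: Steglich esterification (carbodiimide activation with DMAP acyl transfer) should couple the acid with the unhindered primary alcohol of 3 at or below room temperature, where the aryl acetate and the tert-butyl ester are stable.

**Step 3**
Reactants: 4 tert-butyl 3-{[3-(4-acetoxyphenyl)propanoyl]oxy}propanoate
Product: 5 3-{[3-(4-acetoxyphenyl)propanoyl]oxy}propanoic acid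
Conditions: TFA/CH2Cl2 (1:3), rt
Reagents that add atoms: none
Why: Acidolysis of the tert-butyl ester (alkyl–oxygen cleavage through the tert-butyl cation, lost as isobutene) is orthogonal to the aryl acetate and the primary alkyl ester, which need a nucleophile to cleave.

**Step 4**
Reactants: 5 3-{[3-(4-acetoxyphenyl)propanoyl]oxy}propanoic acid (about 4 equiv); 6 pentacosanoic acid (1 equiv)
Product: 7 hexacosyl 3-(4-acetoxyphenyl)propanoate
Conditions: smooth Pt anode, Pt cathode, undivided cell, KOH (5 mol% of total acid), MeOH–hexane, 45 °C, constant current about 0.25 A cm⁻², stopped while the electrolyte is still weakly acidic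
Reagents that add atoms: none
Why: Mixed Kolbe electrolysis: both carboxylates are oxidised at the platinum anode and lose CO2 to give the tetracosyl radical (from 6) and the 2-acyloxyethyl radical (from 5, for which a 1,2-acyloxy shift would be degenerate), and these combine in the reaction layer at the electrode to form the C2–C3 bond of the hexacosyl chain. The closest known reaction type is the classical cross-Kolbe chain extension of fatty acids with ester-bearing co-acids, β-acyloxy acids included. No ring is closed and no stereocentre is formed. The step needs one-electron (radical) rather than two-electron (carbocation, non-Kolbe) chemistry, and this is secured because both radicals are primary and unstabilised, the acyloxy oxygen is β and not α to the radical carbon, and high current density on smooth platinum in weakly acidic methanol favours coupling. The arene must survive the anode, which is secured by the acetate lowering the electron density of the benzene ring, by its distance from the carboxylate that is adsorbed at the electrode, and by the acidic medium that keeps both esters from methanolysis. Cross- against homo-coupling is only statistical, so the cheaply made acid 5 is used in excess, and the two symmetrical homo-coupling products, one much less and one much more polar than 7, should be removable by chromatography.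

**Step 5**
Reactants: 7 hexacosyl 3-(4-acetoxyphenyl)propanoate
Product: 8 hexacosyl 3-(4-hydroxyphenyl)propanoate (target)
Conditions: pyrrolidine (3 equiv), THF, rt to 35 °C; dilute aq. HCl work-up
Reagents that add atoms: none
Why: Chemoselective aminolysis should cleave only the aryl acetate, an activated ester with a phenoxide leaving group, because the secondary amine attacks it far faster than the unactivated hexacosyl alkanoate.

**Compound list**

1 | 3-(4-hydroxyphenyl)propanoic acid | OC(=O)CCc1ccc(O)cc1 | starting material
2 | 3-(4-acetoxyphenyl)propanoic acid | CC(=O)Oc1ccc(CCC(=O)O)cc1 | intermediate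
3 | tert-butyl 3-hydroxypropanoate | CC(C)(C)OC(=O)CCO | starting material
4 | tert-butyl 3-{[3-(4-acetoxyphenyl)propanoyl]oxy}propanoate | CC(=O)Oc1ccc(CCC(=O)OCCC(=O)OC(C)(C)C)cc1 | intermediate
5 | 3-{[3-(4-acetoxyphenyl)propanoyl]oxy}propanoic acid | CC(=O)Oc1ccc(CCC(=O)OCCC(=O)O)cc1 | intermediate
6 | pentacosanoic acid | CCCCCCCCCCCCCCCCCCCCCCCCC(=O)O | starting material
7 | hexacosyl 3-(4-acetoxyphenyl)propanoate | CCCCCCCCCCCCCCCCCCCCCCCCCCOC(=O)CCc1ccc(OC(C)=O)cc1 | intermediate
8 | hexacosyl 3-(4-hydroxyphenyl)propanoate | CCCCCCCCCCCCCCCCCCCCCCCCCCOC(=O)CCc1ccc(O)cc1 | target

**Step count**

Total steps: 5. Longest linear sequence: 5 steps (1 → 2 → 4 → 5 → 7 → 8); 3 and 6 enter as commercial partners.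

**Steps most likely to fail**

Step 4. What may go wrong: over-oxidation at the anode (two-electron non-Kolbe chemistry or attack on the aryl ring), dominance of homo-coupling, and passivation of the anode by waxy deposits. The fallback sets out from 5 and 6 and comes back at 7. Each acid would be condensed with N-hydroxyphthalimide (DIC, CH2Cl2) to give the redox-active esters 1,3-dioxoisoindolin-2-yl pentacosanoate F1 and 1,3-dioxoisoindolin-2-yl 3-{[3-(4-acetoxyphenyl)propanoyl]oxy}propanoate F2. These would then be joined by nickel-electrocatalytic doubly decarboxylative C(sp3)–C(sp3) cross-coupling at the cathode (cat. NiCl2·6H2O with a terpyridine-type ligand, AgNO3 additive, Mg sacrificial anode, RVC cathode, NMP, rt, F2 in excess). This forms the same bond under reductive conditions that cannot oxidise the arene.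

Step 5. What may go wrong: loss of chemoselectivity (aminolysis of the hexacosyl ester beside the aryl acetate) or incomplete conversion because the waxy ester dissolves poorly. The fallback sets out from 7 and comes back at 8. Selectivity is given up: exhaustive methanolysis (K2CO3, MeOH–THF, 50 °C) should release hexacosan-1-ol F3. F3 is then re-esterified with phloretic acid 1 under Fischer conditions (cat. p-TsOH, toluene, reflux, Dean–Stark), where the free phenol does not compete with the aliphatic alcohol.

Step 2. What may go wrong: the activated acid going astray (rearrangement to an N-acylurea), DMAP-mediated transfer of the aryl acetyl group to alcohol 3, or base-induced β-elimination of the β-acyloxy ester. The fallback sets out from 2 and comes back at 5, bypassing 4 and step 3. The bond is made by O-alkylation instead of O-acylation: acid 2, deprotonated in situ with NaHCO3 in water/MeCN, should open β-propiolactone (oxetan-2-one) by SN2 attack of the carboxylate at the CH2–O carbon, and acidification gives 5 directly.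

**Further compounds**

F1 | step 4 | 1,3-dioxoisoindolin-2-yl pentacosanoate | CCCCCCCCCCCCCCCCCCCCCCCCC(=O)ON1C(=O)c2ccccc2C1=O
F2 | step 4 | 1,3-dioxoisoindolin-2-yl 3-{[3-(4-acetoxyphenyl)propanoyl]oxy}propanoate | CC(=O)Oc1ccc(CCC(=O)OCCC(=O)ON2C(=O)c3ccccc3C2=O)cc1
F3 | step 5 | hexacosan-1-ol | CCCCCCCCCCCCCCCCCCCCCCCCCCO
F0 | step 2 | none | none
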